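**Retrosynthetic overview**
- Target ⇐ thirteen-fold O-demethylation of its tridecamethyl ether; no ring is built, all five benzene rings are bought and only joined.
- Ring A–O–ring B ether ⇐ copper-catalysed O-arylation of the central phenol of ring B with 1-bromo-3,5-dimethoxybenzene (joined last).
- Ring C–ring D and ring C–ring E biaryl bonds ⇐ twofold Suzuki coupling of a ring C dibromide with (2,4,6-trimethoxyphenyl)boronic acid (joined second).
- Ring B–O–ring C ether (key C–O bond, joined first) ⇐ new aryloxylation: a phenol with every ortho and para carbon blocked (ring C) attacks through oxygen the quinone monoketal made from 2,4-dimethoxyphenol (ring B).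
- Ring C phenol ⇐ 1,3,5-trimethoxybenzene by tribromination, then single Br/Li exchange, borylation and oxidation.

Assumption: the SMILES has no stereocentre and no axis that can give stable atropisomers (rings C, D and E are each symmetric about their own axis), so the target is achiral and no stereocontrol is needed.

**Step 1**
Reactants: 1 1,3,5-trimethoxybenzene
Product: 2 1,3,5-tribromo-2,4,6-trimethoxybenzene
Conditions: Br2 (3.3 equiv), CH2Cl2, 0 °C → rt
Reagents that add atoms: bromine, BrBr
Why: Exhaustive electrophilic aromatic bromination; each of the three equivalent CH positions is ortho/para to three methoxy groups, and over-reaction is impossible because no CH remains.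

**Step 2**
Reactants: 2 1,3,5-tribromo-2,4,6-trimethoxybenzene
Product: 5 3,5-dibromo-2,4,6-trimethoxyphenol, via aryllithium 3 (not isolated), via lithium aryltrimethoxyborate 4 (not isolated)
Conditions: n-BuLi (1.05 equiv), THF, −78 °C; B(OMe)3, −78 °C → rt; then AcOH, 30% H2O2, 0 °C → rt
Reagents that add atoms: hydrogen peroxide, OO (phenol oxygen of 5); n-butyllithium, CCCC[Li] (lithium of 3 and 4 only); trimethyl borate, COB(OC)OC (boron unit of 4 only)
Why: Bromine–lithium exchange at −78 °C stops after one of the three equivalent bromines with one equivalent of n-BuLi (the aryllithium sits between two chelating methoxy groups), and borylation followed by peracid oxidation of the aryl–boron bond (Hawthorne-type phenol synthesis) gives the phenol.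

**Step 3**
Reactants: 6 2,4-dimethoxyphenol; 5 3,5-dibromo-2,4,6-trimethoxyphenol
Product: 10 2-(3,5-dibromo-2,4,6-trimethoxyphenoxy)-4,6-dimethoxyphenol, via quinone monoketal 7 (not isolated), via mixed aryl methyl ketal 8 (not isolated), via keto tautomer 9 (not isolated)
Conditions: 6, PhI(OAc)2 (1.0 equiv), MeOH, 0 °C; NaHCO3 wash, concentrate; crude 7 added slowly to 5 (2.0 equiv), (PhO)2P(O)OH (10 mol%), 5 Å MS, CH2Cl2/HFIP 4:1, −20 °C → rt
Reagents that add atoms: methanol, CO (second ketal methoxy of 7; one of the two ketal methoxy groups leaves again on the way to 8, so the 4-methoxy of 10 may stem from it)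
Why: Proposed new method: acid-promoted aryloxylation of a quinone monoketal by a phenol that can react only at oxygen. The phosphoric acid in the ionising, non-nucleophilic fluoroalcohol ionises the ketal of 7 to a 2,4-dimethoxyphenoxenium-type ion pair (positive charge at C2, C4 and C6). Phenol 5 has all ortho and para carbons substituted, so C–C coupling is impossible and it adds reversibly through oxygen at C4 to give mixed ketal 8 (sieves remove MeOH). Re-ionisation of 8 (aryloxide is the better leaving group) and collapse of the ion pair at C6, the only unsubstituted carbon next to the carbonyl, gives dienone 9 in a net 1,3-aryloxy shift (SN2'-type), and 9 tautomerises irreversibly to phenol 10; attack at C2 or C4 only gives ketals that revert, so the system funnels to 10. The closest known reaction type is the acid-promoted SN2'-type substitution of quinone monoketals by electron-rich arenes in fluoroalcohols, which forms C–C bonds at the same carbon; here it is extended to an O-nucleophile to form a diaryl ether.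

**Step 4**
Reactants: 10 2-(3,5-dibromo-2,4,6-trimethoxyphenoxy)-4,6-dimethoxyphenol; 11 (2,4,6-trimethoxyphenyl)boronic acid
Product: 12 2-[2,4,6-trimethoxy-3,5-bis(2,4,6-trimethoxyphenyl)phenoxy]-4,6-dimethoxyphenol
Conditions: 11 (4 equiv), Pd(OAc)2 (10 mol%), SPhos (20 mol%), K3PO4, toluene/H2O 10:1, degassed, 100 °C
Reagents that add atoms: none
Why: Twofold Suzuki–Miyaura coupling; the bulky dialkylbiarylphosphine SPhos is suited to tetra-ortho-substituted biaryls, excess 11 offsets protodeboronation, the free phenol is tolerated, and both new axes carry symmetric rings so no stereoelement arises.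

**Step 5**
Reactants: 12 2-[2,4,6-trimethoxy-3,5-bis(2,4,6-trimethoxyphenyl)phenoxy]-4,6-dimethoxyphenol; 13 1-bromo-3,5-dimethoxybenzene
Product: 14 2-(3,5-dimethoxyphenoxy)-1,5-dimethoxy-3-[2,4,6-trimethoxy-3,5-bis(2,4,6-trimethoxyphenyl)phenoxy]benzene (tridecamethyl ether of the target)
Conditions: 13 (2 equiv), CuI (20 mol%), picolinic acid (40 mol%), K3PO4, DMSO, 100 °C
Reagents that add atoms: none
Why: Copper-catalysed Ullmann diaryl ether synthesis; the picolinic acid ligand tolerates phenols with two ortho substituents, bromide 13 is unhindered, and 12 carries no other aryl halide.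

**Step 6**
Reactants: 14 tridecamethyl ether of the target
Product: 15 4-(3,5-dihydroxyphenoxy)-5-[2,4,6-trihydroxy-3,5-bis(2,4,6-trihydroxyphenyl)phenoxy]benzene-1,3-diol (CNP0228669.0)
Conditions: BBr3 (40 equiv), CH2Cl2, −78 °C → rt, 36 h; MeOH then H2O; Sephadex LH-20 under argon
Reagents that add atoms: none
Why: Lewis-acid cleavage of aryl methyl ethers (boron coordination, then SN2 attack of bromide at methyl) removes all thirteen methyl groups while the diaryl ether and biaryl bonds stay intact.

**Compound list**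
1 | 1,3,5-trimethoxybenzene | COc1cc(OC)cc(OC)c1 | starting material
2 | 1,3,5-tribromo-2,4,6-trimethoxybenzene | COc1c(Br)c(OC)c(Br)c(OC)c1Br | intermediate
3 | (3,5-dibromo-2,4,6-trimethoxyphenyl)lithium | [Li]c1c(OC)c(Br)c(OC)c(Br)c1OC | intermediate (not isolated)
4 | lithium (3,5-dibromo-2,4,6-trimethoxyphenyl)trimethoxyborate | [Li+].CO[B-](OC)(OC)c1c(OC)c(Br)c(OC)c(Br)c1OC | intermediate (not isolated)
5 | 3,5-dibromo-2,4,6-trimethoxyphenol | COc1c(O)c(OC)c(Br)c(OC)c1Br | intermediate
6 | 2,4-dimethoxyphenol | COc1ccc(O)c(OC)c1 | starting material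
7 | 2,4,4-trimethoxycyclohexa-2,5-dien-1-one | COC1=CC(OC)(OC)C=CC1=O | intermediate (not isolated)
8 | 4-(3,5-dibromo-2,4,6-trimethoxyphenoxy)-2,4-dimethoxycyclohexa-2,5-dien-1-one (racemic, transient) | COC1=CC(OC)(Oc2c(OC)c(Br)c(OC)c(Br)c2OC)C=CC1=O | intermediate (not isolated)
9 | 6-(3,5-dibromo-2,4,6-trimethoxyphenoxy)-2,4-dimethoxycyclohexa-2,4-dien-1-one (racemic, transient) | COC1=CC(OC)=CC(Oc2c(OC)c(Br)c(OC)c(Br)c2OC)C1=O | intermediate (not isolated)
10 | 2-(3,5-dibromo-2,4,6-trimethoxyphenoxy)-4,6-dimethoxyphenol | COc1cc(OC)c(O)c(Oc2c(OC)c(Br)c(OC)c(Br)c2OC)c1 | intermediate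
11 | (2,4,6-trimethoxyphenyl)boronic acid | COc1cc(OC)c(B(O)O)c(OC)c1 | starting material
12 | 2-[2,4,6-trimethoxy-3,5-bis(2,4,6-trimethoxyphenyl)phenoxy]-4,6-dimethoxyphenol | COc1cc(OC)c(O)c(Oc2c(OC)c(-c3c(OC)cc(OC)cc3OC)c(OC)c(-c3c(OC)cc(OC)cc3OC)c2OC)c1 | intermediate
13 | 1-bromo-3,5-dimethoxybenzene | COc1cc(Br)cc(OC)c1 | starting material
14 | 2-(3,5-dimethoxyphenoxy)-1,5-dimethoxy-3-[2,4,6-trimethoxy-3,5-bis(2,4,6-trimethoxyphenyl)phenoxy]benzene | COc1cc(OC)cc(Oc2c(OC)cc(OC)cc2Oc2c(OC)c(-c3c(OC)cc(OC)cc3OC)c(OC)c(-c3c(OC)cc(OC)cc3OC)c2OC)c1 | intermediate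
15 | 4-(3,5-dihydroxyphenoxy)-5-[2,4,6-trihydroxy-3,5-bis(2,4,6-trihydroxyphenyl)phenoxy]benzene-1,3-diol (achiral, no stereocentre) | Oc1cc(O)cc(Oc2c(O)cc(O)cc2Oc2c(O)c(-c3c(O)cc(O)cc3O)c(O)c(-c3c(O)cc(O)cc3O)c2O)c1 | target

**Totals**
Total step count: 6. Longest linear sequence: 6 (1 → 2 → 5 → 10 → 12 → 14 → 15); 6, 11 and 13 are bought and enter at steps 3, 4 and 5.

**Three steps most likely to fail**

Step 3 (the proposed new step). The electron-rich product 10 may attack 7 through carbon (C–C coupling), the phenol may add at the carbon beta to the carbonyl and give the regioisomeric ether, or 7 may hydrolyse to 2-methoxybenzoquinone. The fallback uses known chemistry, sets out from 5 and returns at 10. Phenol 5 and commercial 2-fluoro-4,6-dimethoxybenzaldehyde (K2CO3, DMF, 130 °C; SNAr activated by the ortho-formyl group) give 2-(3,5-dibromo-2,4,6-trimethoxyphenoxy)-4,6-dimethoxybenzaldehyde F1. Dakin-type Baeyer–Villiger oxidation of this electron-rich aldehyde (mCPBA, CH2Cl2, rt) gives 2-(3,5-dibromo-2,4,6-trimethoxyphenoxy)-4,6-dimethoxyphenyl formate F2, and methanolysis (K2CO3, MeOH, rt) gives 10.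

Step 4. Two tetra-ortho-substituted biaryl bonds must form and 11 protodeboronates readily, so mono-coupled and hydrodebrominated products are likely. The fallback sets out from 10 (with 1 as aryl source) and returns at 12; it replaces the boronic acid by an organozinc under anhydrous conditions. Compound 1 is lithiated (n-BuLi, THF, 0 °C → rt) to (2,4,6-trimethoxyphenyl)lithium F3 and transmetalated with ZnCl2 to chloro(2,4,6-trimethoxyphenyl)zinc F4. Negishi coupling of 10 with F4 (5 equiv, one consumed by the phenol proton; Pd2(dba)3, RuPhos, THF/NMP, 70 °C) gives 12.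

Step 5. The phenol of 12 is flanked by a methoxy group and a very large aryloxy group, so the copper coupling may stall. The fallback sets out from 12 and returns at 14; it is a metal-free arylation with a diaryliodonium salt. Commercial 1-iodo-3,5-dimethoxybenzene is oxidised (mCPBA, TsOH·H2O, MeCN, 55 °C) to 1-[hydroxy(tosyloxy)iodo]-3,5-dimethoxybenzene F5, which arylates 1 in the same pot to (3,5-dimethoxyphenyl)(2,4,6-trimethoxyphenyl)iodonium 4-methylbenzenesulfonate F6. Treating 12 with KOt-Bu and F6 (THF/toluene, rt → 40 °C) transfers the 3,5-dimethoxyphenyl group by ligand coupling at trivalent iodine (the electron-rich trimethoxyphenyl group is not transferred) and gives 14.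

**Further compounds**
F1 | step 3 | 2-(3,5-dibromo-2,4,6-trimethoxyphenoxy)-4,6-dimethoxybenzaldehyde | COc1cc(OC)c(C=O)c(Oc2c(OC)c(Br)c(OC)c(Br)c2OC)c1
F2 | step 3 | 2-(3,5-dibromo-2,4,6-trimethoxyphenoxy)-4,6-dimethoxyphenyl formate | COc1cc(OC)c(OC=O)c(Oc2c(OC)c(Br)c(OC)c(Br)c2OC)c1
F3 | step 4 | (2,4,6-trimethoxyphenyl)lithium | [Li]c1c(OC)cc(OC)cc1OC
F4 | step 4 | chloro(2,4,6-trimethoxyphenyl)zinc | Cl[Zn]c1c(OC)cc(OC)cc1OC
F5 | step 5 | 1-[hydroxy(tosyloxy)iodo]-3,5-dimethoxybenzene | COc1cc(OC)cc(c1)I(O)OS(=O)(=O)c1ccc(C)cc1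
F6 | step 5 | (3,5-dimethoxyphenyl)(2,4,6-trimethoxyphenyl)iodonium 4-methylbenzenesulfonate | COc1cc(OC)cc([I+]c2c(OC)cc(OC)cc2OC)c1.Cc1ccc(cc1)S(=O)(=O)[O-]
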